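Start from what is left.

| setting | beta | alpha | flask |
|---|---|---|---|
| starting material | 10 mM | 5 mM | 10 mM |
| gas | 2.1 mM (held) | 2.1 mM (held) | 2.1 mM (held) |
| free enzyme | 0.01 mol% | 0.01 mol% | 0.01 mol% |
| remark | the very flask that is asked about, followed so far | run made earlier |  |

- beta (time / h: target / %, starting material / %): 1.33: 1, 100; 3.00: 4, 100; 6.00: 4, 100; 15.0: 15, 86
- alpha (time / h: target / %, starting material / %): 5.00: 8, 98; 10.0: 14, 89; 15.0: 18, 79; 20.0: 29, 72

(scatter of a reading: 2 percentage points)

* factor on the rate of making target when 5.0% of the starting material are converted if free enzyme is charged twice over
* factor on the rate when 5.0% of the starting material are converted if free enzyme is charged at 0.001 mol% instead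

- the numbers in the tables scatter with a standard deviation of 2 percentage points
- at the start none of the gas is in solution

The charges and the saturation of gas are set values, so the weight falls on the last readings of starting material left: 86% in beta after 15.0 h and 72% in alpha after 20.0 h. The scatter of 2 percentage points weighs twice as heavily on beta's drop as on alpha's, so beta's reading has to be known best. A relative error in the ratio of the two rates passes unchanged into the factor for doubling, but it enters the factor for the cut to 0.001 mol% raised to the power 3.32.

From the fraction left, beta consumes 0.0933 mM h⁻¹ and alpha 0.0700 mM h⁻¹, each on average up to its last reading. Free enzyme is charged on starting material, so beta holds twice alpha's free enzyme and twice alpha's starting material. The reckoning made here gives 0.415 for n, the apparent order in free enzyme with starting material changing alongside it, defined as the logarithm of the rate ratio over the logarithm of the charge ratio. This n predicts 1.33 for doubling and 0.385 for the cut.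

The forecast differs, with 1.4 and 0.3: “I take about 0.5 order, with wide ranges”.

The flask gives 1.07 and 0.329.

    starting material + free enzyme ⇌ first complex (K = 250 L mol⁻¹, k = 2.70 × 10⁵ L mol⁻¹ h⁻¹)
    first complex → loaded enzyme + first product (k = 1100 h⁻¹)
    second substrate + loaded enzyme ⇌ second complex (K = 640 L mol⁻¹, k = 8.10 × 10⁵ L mol⁻¹ h⁻¹)
    second complex → free enzyme + target (k = 8200 h⁻¹)
    gas ⇌ second substrate, rate k5*(csat - [second substrate]) (kL = 0.0510 h⁻¹)

Read back from the two factors, n is 0.0967 for the flask with the higher charge of free enzyme and 0.483 for the flask charged at 0.001 mol%, larger than for the higher charge. In the flask as charged, at 14.9 h, second substrate has a half-life of 1.0 h by the forward step alone onto loaded enzyme, the resting state at 81.6% of the catalyst, far shorter than the 13.6 h half-time of the gas crossing. Second substrate in that flask stands at 0.171 mM after 15.0 h, which leaves 91.8% of the gap to saturation open.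

The earlier runs and the new flask come from a simulation for substances that don't exist.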